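## Retrosynthetic overview

1. Target 34 comes from global desilylation of ester 33. Ester 33 is disconnected at the acyl–O bond: acid 19 (fragment A, the C14 cyclohexene half) opens the CH2 of spiro-epoxide 32 (fragment B, the C15 lactone half), which gives the tertiary alcohol and the primary ester in one step.
2. Fragment A: the side-chain alkene comes from an E-selective Wittig reaction on aldehyde 12. Its cyclohexene ring is built first, by an enantioselective endo Diels–Alder reaction of diene 6 with but-3-en-2-one (cis centres); the acetyl group is then turned into isopropyl.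
3. Fragment B: the cyclohexenone ring is built first (organocatalytic Michael addition, then aldol condensation, to (R)-cryptone 22). A CuBr·SMe2-catalysed vinyl Grignard addition with formaldehyde trapping sets two centres, and a Corey–Chaykovsky epoxidation sets the quaternary centre.
4. The seven-membered lactone of fragment B is closed last, by ring-closing metathesis.

Assumption: in step 5 the (S)-prolinol-derived oxazaborolidinium catalyst is taken to give the (1R,2S) adduct 8; should the antipode form, the (R)-catalyst is used and nothing else changes.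

## Route

### Fragment A (acid 19)

Step 1
Reactants: 1 prop-2-yn-1-ol
Product: 2 1-methoxy-4-[(prop-2-yn-1-yloxy)methyl]benzene
Conditions: NaH, 4-methoxybenzyl chloride, Bu4NI (cat.), THF, 0 °C to rt
Reagents that add atoms: 4-methoxybenzyl chloride, COc1ccc(CCl)cc1
Why: Williamson ether synthesis masks the alcohol as a PMB ether that can later be removed oxidatively without touching silyl ethers.

Step 2
Reactants: 2 1-methoxy-4-[(prop-2-yn-1-yloxy)methyl]benzene
Product: 3 2-[(1E)-3-[(4-methoxybenzyl)oxy]prop-1-en-1-yl]-4,4,5,5-tetramethyl-1,3,2-dioxaborolane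
Conditions: pinacolborane, Cp2Zr(H)Cl (5 mol%), Et3N (10 mol%), neat, 60 °C
Reagents that add atoms: pinacolborane, [H]B1OC(C)(C)C(C)(C)O1
Why: Cp2Zr(H)Cl-catalysed hydroboration of the terminal alkyne is a syn, anti-Markovnikov addition and gives only the (E)-alkenyl boronate.

Step 3
Reactants: 4 2-bromoprop-2-en-1-ol
Product: 5 [(2-bromoprop-2-en-1-yl)oxy](tert-butyl)dimethylsilane
Conditions: TBSCl, imidazole, CH2Cl2, 0 °C to rt
Reagents that add atoms: tert-butyldimethylsilyl chloride, CC(C)(C)[Si](C)(C)Cl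
Why: Silylation of the primary alcohol gives a TBS ether that is kept until the final deprotection.

Step 4
Reactants: 3 the (E)-alkenyl boronate; 5 the 2-bromoallyl TBS ether
Product: 6 tert-butyl({(3E)-5-[(4-methoxybenzyl)oxy]-2-methylidenepent-3-en-1-yl}oxy)dimethylsilane
Conditions: Pd(PPh3)4 (5 mol%), K3PO4, THF/H2O, 60 °C
Reagents that add atoms: none
Why: Suzuki–Miyaura coupling joins the two sp2 carbons with retention of the E geometry and gives the 1,3-disubstituted diene.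

Step 5
Reactants: 6 the diene; 7 but-3-en-2-one
Product: 8 1-[(1R,2S)-4-{[(tert-butyldimethylsilyl)oxy]methyl}-2-{[(4-methoxybenzyl)oxy]methyl}cyclohex-3-en-1-yl]ethan-1-one
Conditions: (S)-o-tolyl-CBS oxazaborolidine·Tf2NH (15 mol%), CH2Cl2, −78 to −40 °C
Reagents that add atoms: none
Why: Lewis-acid-catalysed Diels–Alder reaction in which both diene substituents direct the acetyl carbon next to the CH2OPMB carbon, the endo transition state makes the two new centres cis, and the chiral oxazaborolidinium blocks one face of the bound enone to set the absolute configuration.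

Step 6
Reactants: 8 the cis methyl ketone
Product: 9 tert-butyl({(3S,4R)-3-{[(4-methoxybenzyl)oxy]methyl}-4-(prop-1-en-2-yl)cyclohex-1-en-1-yl}methoxy)dimethylsilane
Conditions: Cp2TiMe2, toluene, 70 °C, dark
Reagents that add atoms: dimethyltitanocene, C[Ti](C)(C1C=CC=C1)C1C=CC=C1
Why: Petasis methylenation is non-basic, so the epimerisable cis centre next to the ketone is not disturbed.

Step 7
Reactants: 9 the isopropenyl compound
Product: 10 tert-butyl({(3R,4S)-3-{[(4-methoxybenzyl)oxy]methyl}-4-(propan-2-yl)cyclohex-1-en-1-yl}methoxy)dimethylsilane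
Conditions: H2 (1 atm), RhCl(PPh3)3 (5 mol%), benzene, rt
Reagents that add atoms: none
Why: Homogeneous hydrogenation with RhCl(PPh3)3 reduces the 1,1-disubstituted alkene much faster than the trisubstituted ring alkene and creates no stereocentre (the descriptors change only through CIP priorities).

Step 8
Reactants: 10 the PMB ether
Product: 11 [(1R,6S)-3-{[(tert-butyldimethylsilyl)oxy]methyl}-6-(propan-2-yl)cyclohex-2-en-1-yl]methanol
Conditions: DDQ, CH2Cl2/pH 7 buffer, 0 °C
Reagents that add atoms: none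
Why: Oxidative PMB cleavage by DDQ leaves the TBS ether and the ring alkene intact.

Step 9
Reactants: 11 the primary alcohol
Product: 12 (1R,6S)-3-{[(tert-butyldimethylsilyl)oxy]methyl}-6-(propan-2-yl)cyclohex-2-ene-1-carbaldehyde
Conditions: Dess–Martin periodinane, NaHCO3, CH2Cl2, 0 °C; used crude
Reagents that add atoms: none
Why: Buffered Dess–Martin oxidation gives the β,γ-unsaturated aldehyde without base, so C1 is not epimerised and the alkene does not move into conjugation.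

Step 10
Reactants: 13 prop-2-en-1-yl bromoacetate
Product: 15 prop-2-en-1-yl (triphenyl-λ5-phosphanylidene)acetate, via phosphonium bromide 14 (not isolated)
Conditions: PPh3, toluene, rt; then aq. NaOH, CH2Cl2, 0 °C
Reagents that add atoms: triphenylphosphine, c1ccc(cc1)P(c1ccccc1)c1ccccc1
Why: SN2 quaternisation of PPh3 followed by deprotonation of the acidic phosphonium salt gives the stabilised ylide.

Step 11
Reactants: 15 the stabilised ylide
Product: 17 prop-2-en-1-yl 2-(triphenyl-λ5-phosphanylidene)-3-{[tri(propan-2-yl)silyl]oxy}propanoate, via phosphonium chloride 16 (not isolated)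
Conditions: (chloromethoxy)tri(propan-2-yl)silane, CH2Cl2, 0 °C to rt; then aq. NaOH
Reagents that add atoms: (chloromethoxy)tri(propan-2-yl)silane, ClCO[Si](C(C)C)(C(C)C)C(C)C
Why: C-alkylation of the stabilised ylide by the reactive α-chloro ether, then deprotonation, puts a TIPS-protected hydroxymethyl group on the ylide carbon.

Step 12
Reactants: 12 the aldehyde; 17 the substituted ylide
Product: 18 prop-2-en-1-yl (2E)-3-[(1R,6S)-3-{[(tert-butyldimethylsilyl)oxy]methyl}-6-(propan-2-yl)cyclohex-2-en-1-yl]-2-({[tri(propan-2-yl)silyl]oxy}methyl)prop-2-enoate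
Conditions: toluene, 60 °C
Reagents that add atoms: none
Why: Wittig olefination with a stabilised α-substituted ylide is E-selective (ester trans to the ring carbon), and the neutral ylide is too weak a base to epimerise C1.

Step 13
Reactants: 18 the allyl ester
Product: 19 (2E)-3-[(1R,6S)-3-{[(tert-butyldimethylsilyl)oxy]methyl}-6-(propan-2-yl)cyclohex-2-en-1-yl]-2-({[tri(propan-2-yl)silyl]oxy}methyl)prop-2-enoic acid
Conditions: Pd(PPh3)4 (5 mol%), morpholine, THF, rt
Reagents that add atoms: none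
Why: Pd(PPh3)4-catalysed allyl transfer to morpholine (Tsuji–Trost deallylation) frees the acid under neutral conditions that spare the silyl ethers and the doubly allylic C1–H.

### Fragment B (spiro-epoxide lactone 32)

Step 14
Reactants: 20 3-methylbutanal; 7 but-3-en-2-one
Product: 21 (2R)-5-oxo-2-(propan-2-yl)hexanal
Conditions: (R)-2-[methoxy(diphenyl)methyl]pyrrolidine (5 mol%), ethyl 3,4-dihydroxybenzoate (20 mol%), neat, 4 °C
Reagents that add atoms: none
Why: Enamine-catalysed Michael addition in which the diphenyl(methoxy)methyl group shields one face of the E-enamine, so the enone adds to the open face and sets the R centre.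

Step 15
Reactants: 21 the keto aldehyde
Product: 22 (4R)-4-(propan-2-yl)cyclohex-2-en-1-one
Conditions: LiOH (20 mol%), iPrOH, rt
Reagents that add atoms: none
Why: Intramolecular aldol condensation of the methyl ketone onto the aldehyde closes the cyclohexenone and moves the stereocentre to the non-enolisable γ-position.

Step 16
Reactants: 22 (R)-cryptone
Product: 24 (2R,3R,4R)-3-ethenyl-2-(hydroxymethyl)-4-(propan-2-yl)cyclohexan-1-one, via magnesium enolate 23 (not isolated)
Conditions: vinylmagnesium bromide, CuBr·SMe2 (10 mol%), THF, −78 °C; then monomeric CH2O in THF, −78 to −40 °C; aq. NH4Cl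
Reagents that add atoms: vinylmagnesium bromide, C=C[Mg]Br; formaldehyde, C=O
Why: CuBr·SMe2-catalysed conjugate addition delivers the vinyl group anti to the isopropyl group, and aldol trapping of the regiodefined enolate by formaldehyde occurs anti to the new vinyl group, giving the all-trans, all-equatorial ketone.

Step 17
Reactants: 24 the β-hydroxy ketone
Product: 25 (2R,3R,4R)-2-{[(tert-butyldimethylsilyl)oxy]methyl}-3-ethenyl-4-(propan-2-yl)cyclohexan-1-one
Conditions: TBSCl, imidazole, CH2Cl2, 0 °C to rt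
Reagents that add atoms: tert-butyldimethylsilyl chloride, CC(C)(C)[Si](C)(C)Cl
Why: Silylation blocks retro-aldol loss of formaldehyde and removes the acidic OH before the ylide step.

Step 18
Reactants: 25 the silyloxy ketone
Product: 26 tert-butyl{[(3S,4R,5R,6R)-5-ethenyl-6-(propan-2-yl)-1-oxaspiro[2.5]octan-4-yl]methoxy}dimethylsilane
Conditions: Me3S+ I−, n-BuLi, THF, −10 to 0 °C
Reagents that add atoms: trimethylsulfonium iodide, C[S+](C)C.[I-]
Why: Corey–Chaykovsky epoxidation in which the small sulfonium ylide adds irreversibly along the axial trajectory, so the CH2 ends axial (cis to the CH2OTBS arm) and the oxygen equatorial, which sets the quaternary S centre.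

Step 19
Reactants: 26 the epoxy silyl ether
Product: 27 [(3S,4R,5R,6R)-5-ethenyl-6-(propan-2-yl)-1-oxaspiro[2.5]octan-4-yl]methanol
Conditions: TBAF, THF, 0 °C to rt
Reagents that add atoms: none
Why: Fluoride desilylation frees the primary alcohol, and the oxirane is safe because the alkoxide could only open it in a disfavoured 5-endo or 4-exo mode.

Step 20
Reactants: 27 the epoxy alcohol
Product: 28 (3S,4S,5R,6R)-5-ethenyl-6-(propan-2-yl)-1-oxaspiro[2.5]octane-4-carboxylic acid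
Conditions: TEMPO (10 mol%), NaClO2, NaOCl (5 mol%), MeCN/pH 6.7 phosphate buffer, 35 °C
Reagents that add atoms: sodium chlorite, [Na+].[O-]Cl=O
Why: TEMPO/chlorite oxidation takes the primary alcohol to the acid near neutral pH, and the oxirane survives because carboxylate attack on its CH2 would be 5-endo and its equatorial C–O bond is not aligned with the axial α C–H bond for elimination.

Step 21
Reactants: 29 2-(bromomethyl)prop-2-enoic acid
Product: 30 2-(trimethylsilyl)ethyl 2-(bromomethyl)prop-2-enoate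
Conditions: 2-(trimethylsilyl)ethanol, DCC, DMAP (5 mol%), CH2Cl2, 0 °C
Reagents that add atoms: 2-(trimethylsilyl)ethanol, C[Si](C)(C)CCO
Why: Steglich esterification installs a fluoride-labile ester so that the last step can remove all protecting groups together.

Step 22
Reactants: 28 the epoxy acid; 30 the allylic bromide
Product: 31 2-{[2-(trimethylsilyl)ethoxy]carbonyl}prop-2-en-1-yl (3S,4S,5R,6R)-5-ethenyl-6-(propan-2-yl)-1-oxaspiro[2.5]octane-4-carboxylate
Conditions: KHCO3, DMF, 0 °C to rt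
Reagents that add atoms: none
Why: The potassium carboxylate is O-alkylated (SN2) by the highly reactive allylic bromide under conditions too mild to enolise the ester or open the oxirane.

Step 23
Reactants: 31 the triene ester
Product: 32 2-(trimethylsilyl)ethyl (5aS,6R,9S,9aS)-1-oxo-6-(propan-2-yl)-3,5a,6,7,8,9a-hexahydro-1H-spiro[2-benzoxepine-9,2'-oxirane]-4-carboxylate
Conditions: second-generation Hoveyda–Grubbs catalyst RuCl2(H2IMes)(=CH-C6H4-2-OiPr) (10 mol%), toluene (0.003 M), 80 °C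
Reagents that add atoms: none
Why: Ring-closing metathesis between the vinyl group and the acrylate methylene forms the trans-fused seven-membered lactone, and the ring forces the OCH2 group and the ring carbon cis on the new trisubstituted alkene, which is the required geometry.

### Union and deprotection

Step 24
Reactants: 19 acid of fragment A; 32 spiro-epoxide lactone of fragment B
Product: 33 2-(trimethylsilyl)ethyl (5aS,6R,9S,9aS)-9-({[(2E)-3-[(1R,6S)-3-{[(tert-butyldimethylsilyl)oxy]methyl}-6-(propan-2-yl)cyclohex-2-en-1-yl]-2-({[tri(propan-2-yl)silyl]oxy}methyl)prop-2-enoyl]oxy}methyl)-9-hydroxy-1-oxo-6-(propan-2-yl)-1,3,5a,6,7,8,9,9a-octahydro-2-benzoxepine-4-carboxylate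
Conditions: 19 (2 equiv), Cs2CO3 (0.3 equiv), DMF, 75 °C
Reagents that add atoms: none
Why: The Cs salt of 19 opens the oxirane by SN2 attack at the unsubstituted CH2, so the quaternary C–O bond is untouched (9S retained), the excess free acid protonates the tertiary alkoxide, and no free primary alcohol ever sits next to the lactone carbonyl.

Step 25
Reactants: 33 the protected ester
Product: 34 (5aS,6R,9S,9aS)-9-hydroxy-9-({[(2E)-2-(hydroxymethyl)-3-[(1R,6S)-3-(hydroxymethyl)-6-(propan-2-yl)cyclohex-2-en-1-yl]prop-2-enoyl]oxy}methyl)-1-oxo-6-(propan-2-yl)-1,3,5a,6,7,8,9,9a-octahydro-2-benzoxepine-4-carboxylic acid (CNP0361406.5)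
Conditions: TBAF, AcOH (1:1), THF, 0 °C to rt
Reagents that add atoms: none
Why: Fluoride cleaves both silyl ethers and fragments the 2-(trimethylsilyl)ethyl ester (loss of ethene and Me3SiF), while the acetic acid buffer suppresses alkoxide-driven acyl migration and translactonisation, and no stereocentre is touched.

## Compound list

1 | prop-2-yn-1-ol | C#CCO | starting material
2 | 1-methoxy-4-[(prop-2-yn-1-yloxy)methyl]benzene | COc1ccc(COCC#C)cc1 | intermediate
3 | 2-[(1E)-3-[(4-methoxybenzyl)oxy]prop-1-en-1-yl]-4,4,5,5-tetramethyl-1,3,2-dioxaborolane | COc1ccc(COC/C=C/B2OC(C)(C)C(C)(C)O2)cc1 | intermediate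
4 | 2-bromoprop-2-en-1-ol | OCC(Br)=C | starting material
5 | [(2-bromoprop-2-en-1-yl)oxy](tert-butyl)dimethylsilane | CC(C)(C)[Si](C)(C)OCC(Br)=C | intermediate
6 | tert-butyl({(3E)-5-[(4-methoxybenzyl)oxy]-2-methylidenepent-3-en-1-yl}oxy)dimethylsilane | COc1ccc(COC/C=C/C(=C)CO[Si](C)(C)C(C)(C)C)cc1 | intermediate
7 | but-3-en-2-one | CC(=O)C=C | starting material
8 | 1-[(1R,2S)-4-{[(tert-butyldimethylsilyl)oxy]methyl}-2-{[(4-methoxybenzyl)oxy]methyl}cyclohex-3-en-1-yl]ethan-1-one | COc1ccc(COC[C@H]2C=C(CO[Si](C)(C)C(C)(C)C)CC[C@H]2C(C)=O)cc1 | intermediate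
9 | tert-butyl({(3S,4R)-3-{[(4-methoxybenzyl)oxy]methyl}-4-(prop-1-en-2-yl)cyclohex-1-en-1-yl}methoxy)dimethylsilane | COc1ccc(COC[C@H]2C=C(CO[Si](C)(C)C(C)(C)C)CC[C@H]2C(C)=C)cc1 | intermediate
10 | tert-butyl({(3R,4S)-3-{[(4-methoxybenzyl)oxy]methyl}-4-(propan-2-yl)cyclohex-1-en-1-yl}methoxy)dimethylsilane | COc1ccc(COC[C@H]2C=C(CO[Si](C)(C)C(C)(C)C)CC[C@H]2C(C)C)cc1 | intermediate
11 | [(1R,6S)-3-{[(tert-butyldimethylsilyl)oxy]methyl}-6-(propan-2-yl)cyclohex-2-en-1-yl]methanol | OC[C@H]1C=C(CO[Si](C)(C)C(C)(C)C)CC[C@H]1C(C)C | intermediate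
12 | (1R,6S)-3-{[(tert-butyldimethylsilyl)oxy]methyl}-6-(propan-2-yl)cyclohex-2-ene-1-carbaldehyde | O=C[C@H]1C=C(CO[Si](C)(C)C(C)(C)C)CC[C@H]1C(C)C | intermediate
13 | prop-2-en-1-yl bromoacetate | C=CCOC(=O)CBr | starting material
14 | [2-oxo-2-(prop-2-en-1-yloxy)ethyl]triphenylphosphonium bromide | C=CCOC(=O)C[P+](c1ccccc1)(c1ccccc1)c1ccccc1.[Br-] | intermediate
15 | prop-2-en-1-yl (triphenyl-λ5-phosphanylidene)acetate | C=CCOC(=O)C=P(c1ccccc1)(c1ccccc1)c1ccccc1 | intermediate
16 | [1-oxo-1-(prop-2-en-1-yloxy)-3-{[tri(propan-2-yl)silyl]oxy}propan-2-yl]triphenylphosphonium chloride | C=CCOC(=O)C(CO[Si](C(C)C)(C(C)C)C(C)C)[P+](c1ccccc1)(c1ccccc1)c1ccccc1.[Cl-] | intermediate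
17 | prop-2-en-1-yl 2-(triphenyl-λ5-phosphanylidene)-3-{[tri(propan-2-yl)silyl]oxy}propanoate | C=CCOC(=O)C(CO[Si](C(C)C)(C(C)C)C(C)C)=P(c1ccccc1)(c1ccccc1)c1ccccc1 | intermediate
18 | prop-2-en-1-yl (2E)-3-[(1R,6S)-3-{[(tert-butyldimethylsilyl)oxy]methyl}-6-(propan-2-yl)cyclohex-2-en-1-yl]-2-({[tri(propan-2-yl)silyl]oxy}methyl)prop-2-enoate | C=CCOC(=O)/C(=C/[C@H]1C=C(CO[Si](C)(C)C(C)(C)C)CC[C@H]1C(C)C)CO[Si](C(C)C)(C(C)C)C(C)C | intermediate
19 | (2E)-3-[(1R,6S)-3-{[(tert-butyldimethylsilyl)oxy]methyl}-6-(propan-2-yl)cyclohex-2-en-1-yl]-2-({[tri(propan-2-yl)silyl]oxy}methyl)prop-2-enoic acid | OC(=O)/C(=C/[C@H]1C=C(CO[Si](C)(C)C(C)(C)C)CC[C@H]1C(C)C)CO[Si](C(C)C)(C(C)C)C(C)C | intermediate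
20 | 3-methylbutanal | CC(C)CC=O | starting material
21 | (2R)-5-oxo-2-(propan-2-yl)hexanal | CC(C)[C@H](C=O)CCC(C)=O | intermediate
22 | (4R)-4-(propan-2-yl)cyclohex-2-en-1-one | CC(C)[C@H]1CCC(=O)C=C1 | intermediate
23 | bromo{[(3R,4R)-3-ethenyl-4-(propan-2-yl)cyclohex-1-en-1-yl]oxy}magnesium | CC(C)[C@H]1CCC(O[Mg]Br)=C[C@@H]1C=C | intermediate
24 | (2R,3R,4R)-3-ethenyl-2-(hydroxymethyl)-4-(propan-2-yl)cyclohexan-1-one | CC(C)[C@H]1CCC(=O)[C@@H](CO)[C@@H]1C=C | intermediate
25 | (2R,3R,4R)-2-{[(tert-butyldimethylsilyl)oxy]methyl}-3-ethenyl-4-(propan-2-yl)cyclohexan-1-one | CC(C)[C@H]1CCC(=O)[C@@H](CO[Si](C)(C)C(C)(C)C)[C@@H]1C=C | intermediate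
26 | tert-butyl{[(3S,4R,5R,6R)-5-ethenyl-6-(propan-2-yl)-1-oxaspiro[2.5]octan-4-yl]methoxy}dimethylsilane | CC(C)[C@H]1CC[C@@]2(CO2)[C@@H](CO[Si](C)(C)C(C)(C)C)[C@@H]1C=C | intermediate
27 | [(3S,4R,5R,6R)-5-ethenyl-6-(propan-2-yl)-1-oxaspiro[2.5]octan-4-yl]methanol | CC(C)[C@H]1CC[C@@]2(CO2)[C@@H](CO)[C@@H]1C=C | intermediate
28 | (3S,4S,5R,6R)-5-ethenyl-6-(propan-2-yl)-1-oxaspiro[2.5]octane-4-carboxylic acid | CC(C)[C@H]1CC[C@@]2(CO2)[C@@H](C(=O)O)[C@@H]1C=C | intermediate
29 | 2-(bromomethyl)prop-2-enoic acid | OC(=O)C(=C)CBr | starting material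
30 | 2-(trimethylsilyl)ethyl 2-(bromomethyl)prop-2-enoate | C[Si](C)(C)CCOC(=O)C(=C)CBr | intermediate
31 | 2-{[2-(trimethylsilyl)ethoxy]carbonyl}prop-2-en-1-yl (3S,4S,5R,6R)-5-ethenyl-6-(propan-2-yl)-1-oxaspiro[2.5]octane-4-carboxylate | CC(C)[C@H]1CC[C@@]2(CO2)[C@@H](C(=O)OCC(=C)C(=O)OCC[Si](C)(C)C)[C@@H]1C=C | intermediate
32 | 2-(trimethylsilyl)ethyl (5aS,6R,9S,9aS)-1-oxo-6-(propan-2-yl)-3,5a,6,7,8,9a-hexahydro-1H-spiro[2-benzoxepine-9,2'-oxirane]-4-carboxylate | CC(C)[C@H]1CC[C@@]3(CO3)[C@H]2C(=O)OCC(C(=O)OCC[Si](C)(C)C)=C[C@H]12 | intermediate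
33 | 2-(trimethylsilyl)ethyl (5aS,6R,9S,9aS)-9-({[(2E)-3-[(1R,6S)-3-{[(tert-butyldimethylsilyl)oxy]methyl}-6-(propan-2-yl)cyclohex-2-en-1-yl]-2-({[tri(propan-2-yl)silyl]oxy}methyl)prop-2-enoyl]oxy}methyl)-9-hydroxy-1-oxo-6-(propan-2-yl)-1,3,5a,6,7,8,9,9a-octahydro-2-benzoxepine-4-carboxylate | CC(C)[C@H]1CC[C@@](O)(COC(=O)/C(=C/[C@H]2C=C(CO[Si](C)(C)C(C)(C)C)CC[C@H]2C(C)C)CO[Si](C(C)C)(C(C)C)C(C)C)[C@H]2C(=O)OCC(C(=O)OCC[Si](C)(C)C)=C[C@H]12 | intermediate
34 | (5aS,6R,9S,9aS)-9-hydroxy-9-({[(2E)-2-(hydroxymethyl)-3-[(1R,6S)-3-(hydroxymethyl)-6-(propan-2-yl)cyclohex-2-en-1-yl]prop-2-enoyl]oxy}methyl)-1-oxo-6-(propan-2-yl)-1,3,5a,6,7,8,9,9a-octahydro-2-benzoxepine-4-carboxylic acid | CC(C)[C@H]1CC[C@@](O)(COC(=O)/C(=C/[C@H]2C=C(CO)CC[C@H]2C(C)C)CO)[C@H]2C(=O)OCC(C(=O)O)=C[C@H]12 | target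

## Step count and risks

Total step count: 25.
Longest linear sequence: 12 steps (steps 1, 2, 4, 5, 6, 7, 8, 9, 12, 13, 24, 25).

**Step 24 (epoxide opening by the acid).** The oxirane CH2 is neopentyl-like and shielded by two syn-axial hydrogens, and the nucleophile is a hindered α-branched carboxylate. The opening may be too slow, and long heating may damage the unsaturated lactone. The fallback makes the same ester by acylating a diol and sets out from 26.
- Heating 26 with NaH and 4-methoxybenzyl alcohol in DMF at 90 °C opens the oxirane at CH2 to give (1S,2R,3R,4R)-2-{[(tert-butyldimethylsilyl)oxy]methyl}-3-ethenyl-1-{[(4-methoxybenzyl)oxy]methyl}-4-(propan-2-yl)cyclohexan-1-ol F1.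
- TBAF gives (1S,2R,3R,4R)-3-ethenyl-2-(hydroxymethyl)-1-{[(4-methoxybenzyl)oxy]methyl}-4-(propan-2-yl)cyclohexan-1-ol F2.
- TEMPO/NaOCl/NaClO2 oxidation gives (1S,2S,5R,6R)-6-ethenyl-2-hydroxy-2-{[(4-methoxybenzyl)oxy]methyl}-5-(propan-2-yl)cyclohexane-1-carboxylic acid F3.
- Alkylation with 30 (KHCO3, DMF) gives 2-{[2-(trimethylsilyl)ethoxy]carbonyl}prop-2-en-1-yl (1S,2S,5R,6R)-6-ethenyl-2-hydroxy-2-{[(4-methoxybenzyl)oxy]methyl}-5-(propan-2-yl)cyclohexane-1-carboxylate F4.
- Ring-closing metathesis (second-generation Hoveyda–Grubbs catalyst RuCl2(H2IMes)(=CH-C6H4-2-OiPr), toluene, 80 °C) gives 2-(trimethylsilyl)ethyl (5aS,6R,9S,9aS)-9-hydroxy-9-{[(4-methoxybenzyl)oxy]methyl}-1-oxo-6-(propan-2-yl)-1,3,5a,6,7,8,9,9a-octahydro-2-benzoxepine-4-carboxylate F5.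
- DDQ in CH2Cl2/pH 7 buffer at 0 °C frees 2-(trimethylsilyl)ethyl (5aS,6R,9S,9aS)-9-hydroxy-9-(hydroxymethyl)-1-oxo-6-(propan-2-yl)-1,3,5a,6,7,8,9,9a-octahydro-2-benzoxepine-4-carboxylate F6.
- F6 is acylated at once at its primary hydroxyl with 19 (Yamaguchi esterification: 2,4,6-trichlorobenzoyl chloride, Et3N, then DMAP, toluene, 0 °C), before the free CH2OH can attack the neighbouring lactone carbonyl. The branch comes back to the route at 33.

**Step 12 (Wittig reaction).** The hindered ylide 17 needs heat, and the cis β,γ-unsaturated aldehyde 12 can epimerise at C1 or slip into conjugation. The fallback replaces the olefination by a fast low-temperature aldol addition and a separate elimination, and sets out from 12.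
- Methyl 3-hydroxypropanoate is silylated (TIPSCl, imidazole) to methyl 3-{[tri(propan-2-yl)silyl]oxy}propanoate F7.
- Its lithium enolate (LiN(iPr)2, THF, −78 °C) adds to 12 within minutes to give methyl 3-[(1R,6S)-3-{[(tert-butyldimethylsilyl)oxy]methyl}-6-(propan-2-yl)cyclohex-2-en-1-yl]-3-hydroxy-2-({[tri(propan-2-yl)silyl]oxy}methyl)propanoate F8 (mixture at the two new centres, both lost later).
- MsCl/Et3N gives methyl 3-[(1R,6S)-3-{[(tert-butyldimethylsilyl)oxy]methyl}-6-(propan-2-yl)cyclohex-2-en-1-yl]-3-[(methanesulfonyl)oxy]-2-({[tri(propan-2-yl)silyl]oxy}methyl)propanoate F9.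
- DBU-mediated E1cB elimination gives methyl (2E)-3-[(1R,6S)-3-{[(tert-butyldimethylsilyl)oxy]methyl}-6-(propan-2-yl)cyclohex-2-en-1-yl]-2-({[tri(propan-2-yl)silyl]oxy}methyl)prop-2-enoate F10.
- Me3SnOH in 1,2-dichloroethane at 80 °C cleaves the methyl ester, and the branch comes back to the route at 19.

**Step 16 (conjugate addition with formaldehyde trapping).** Trapping the magnesium enolate with monomeric formaldehyde is capricious: proton transfer, double addition and dehydration to the α-methylene ketone all compete. The fallback separates the two bond formations and sets out from 22.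
- The same CuBr·SMe2-catalysed vinylmagnesium bromide addition, run with Me3SiCl, gives trimethyl{[(3R,4R)-3-ethenyl-4-(propan-2-yl)cyclohex-1-en-1-yl]oxy}silane F11.
- A Mukaiyama aldol reaction of F11 with aqueous formaldehyde and Yb(OTf)3 (THF/H2O, rt) hydroxymethylates C2 anti to the vinyl group, and the branch comes back to the route at 24.

## Further compounds

F1 | step 24 | (1S,2R,3R,4R)-2-{[(tert-butyldimethylsilyl)oxy]methyl}-3-ethenyl-1-{[(4-methoxybenzyl)oxy]methyl}-4-(propan-2-yl)cyclohexan-1-ol | CC(C)[C@H]1CC[C@@](O)(COCc2ccc(OC)cc2)[C@@H](CO[Si](C)(C)C(C)(C)C)[C@@H]1C=C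
F2 | step 24 | (1S,2R,3R,4R)-3-ethenyl-2-(hydroxymethyl)-1-{[(4-methoxybenzyl)oxy]methyl}-4-(propan-2-yl)cyclohexan-1-ol | CC(C)[C@H]1CC[C@@](O)(COCc2ccc(OC)cc2)[C@@H](CO)[C@@H]1C=C
F3 | step 24 | (1S,2S,5R,6R)-6-ethenyl-2-hydroxy-2-{[(4-methoxybenzyl)oxy]methyl}-5-(propan-2-yl)cyclohexane-1-carboxylic acid | CC(C)[C@H]1CC[C@@](O)(COCc2ccc(OC)cc2)[C@@H](C(O)=O)[C@@H]1C=C
F4 | step 24 | 2-{[2-(trimethylsilyl)ethoxy]carbonyl}prop-2-en-1-yl (1S,2S,5R,6R)-6-ethenyl-2-hydroxy-2-{[(4-methoxybenzyl)oxy]methyl}-5-(propan-2-yl)cyclohexane-1-carboxylate | CC(C)[C@H]1CC[C@@](O)(COCc2ccc(OC)cc2)[C@@H](C(=O)OCC(=C)C(=O)OCC[Si](C)(C)C)[C@@H]1C=C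
F5 | step 24 | 2-(trimethylsilyl)ethyl (5aS,6R,9S,9aS)-9-hydroxy-9-{[(4-methoxybenzyl)oxy]methyl}-1-oxo-6-(propan-2-yl)-1,3,5a,6,7,8,9,9a-octahydro-2-benzoxepine-4-carboxylate | CC(C)[C@H]1CC[C@@](O)(COCc3ccc(OC)cc3)[C@H]2C(=O)OCC(C(=O)OCC[Si](C)(C)C)=C[C@H]12
F6 | step 24 | 2-(trimethylsilyl)ethyl (5aS,6R,9S,9aS)-9-hydroxy-9-(hydroxymethyl)-1-oxo-6-(propan-2-yl)-1,3,5a,6,7,8,9,9a-octahydro-2-benzoxepine-4-carboxylate | CC(C)[C@H]1CC[C@@](O)(CO)[C@H]2C(=O)OCC(C(=O)OCC[Si](C)(C)C)=C[C@H]12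
F7 | step 12 | methyl 3-{[tri(propan-2-yl)silyl]oxy}propanoate | COC(=O)CCO[Si](C(C)C)(C(C)C)C(C)C
F8 | step 12 | methyl 3-[(1R,6S)-3-{[(tert-butyldimethylsilyl)oxy]methyl}-6-(propan-2-yl)cyclohex-2-en-1-yl]-3-hydroxy-2-({[tri(propan-2-yl)silyl]oxy}methyl)propanoate | COC(=O)C(CO[Si](C(C)C)(C(C)C)C(C)C)C(O)[C@H]1C=C(CO[Si](C)(C)C(C)(C)C)CC[C@H]1C(C)C
F9 | step 12 | methyl 3-[(1R,6S)-3-{[(tert-butyldimethylsilyl)oxy]methyl}-6-(propan-2-yl)cyclohex-2-en-1-yl]-3-[(methanesulfonyl)oxy]-2-({[tri(propan-2-yl)silyl]oxy}methyl)propanoate | COC(=O)C(CO[Si](C(C)C)(C(C)C)C(C)C)C(OS(C)(=O)=O)[C@H]1C=C(CO[Si](C)(C)C(C)(C)C)CC[C@H]1C(C)C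
F10 | step 12 | methyl (2E)-3-[(1R,6S)-3-{[(tert-butyldimethylsilyl)oxy]methyl}-6-(propan-2-yl)cyclohex-2-en-1-yl]-2-({[tri(propan-2-yl)silyl]oxy}methyl)prop-2-enoate | COC(=O)/C(=C/[C@H]1C=C(CO[Si](C)(C)C(C)(C)C)CC[C@H]1C(C)C)CO[Si](C(C)C)(C(C)C)C(C)C
F11 | step 16 | trimethyl{[(3R,4R)-3-ethenyl-4-(propan-2-yl)cyclohex-1-en-1-yl]oxy}silane | CC(C)[C@H]1CCC(O[Si](C)(C)C)=C[C@@H]1C=C
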